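**Plan**

- The last cut removes ten O-benzyl groups. Ring C is then cut at C2–C3, C3–C4 and C1–C6: C3 (with its OH), C4 (O to ring D), C5 and C6 come from a cyclobutenone carrying ring D; C1 (O to ring B) and C2 come from the ethynyl ether of the AB phenol.
- The cut is possible because ring C has its C3 hydroxyl meta to the C1 ether oxygen, with C2 and C6 unsubstituted: a resorcinol monoether, the pattern a vinylketene and an ynol ether give.
- The AB ynol ether is cut at the O–C(sp) bond on B4 and at the ring A–O–ring B bond (copper coupling of the ring A phenol with a ring B bromide). Ring B comes from 2,3,4-trihydroxybenzaldehyde: formyl becomes the B3 oxygen, bromine marks B1.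
- Forward: rings A, B and D enter as arenes; A and B are joined first, the B4 oxygen is ethynylated, ring C is built last between the AB and D halves, then hydrogenolysis.
- Stereochemistry: the target has no stereocentre; the one sp3 centre of the cyclobutenone is racemic and becomes aromatic.

Key step: step 16

Assumption: the cyclobutenone is used as the racemate because the target is achiral, and 1,3,5-tris(benzyloxy)benzene is taken as a purchasable compound.

Ring labels: ring A is the 2,4,6-trioxygenated end ring, ring B the penta-oxygenated ring (B1 bears the O to ring A, B2 is CH, B4 bears the O to ring C), ring C the central ring, ring D the 3,4,5-trioxygenated end ring.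

**Ring D half (steps 1–4)**

Step 1
Reactants: 1 3,4,5-tris(benzyloxy)benzaldehyde
Product: 3 3,4,5-tris(benzyloxy)phenol, via aryl formate 2 (not isolated)
Conditions: mCPBA, CH2Cl2, 0 °C → rt; then K2CO3 (cat.), MeOH, rt
Reagents that add atoms: mCPBA (3-chloroperoxybenzoic acid), OOC(=O)c1cccc(Cl)c1
Why: Baeyer–Villiger oxidation of an aldehyde with a para-alkoxy group, in which the electron-rich aryl group migrates to give the formate that methanol then cleaves.

Step 2
Reactants: 3 3,4,5-tris(benzyloxy)phenol; 4 bromoacetic acid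
Product: 5 [3,4,5-tris(benzyloxy)phenoxy]acetic acid
Conditions: NaH (2.5 equiv), THF, 0 °C → reflux; then 1 M HCl
Reagents that add atoms: none
Why: Williamson ether synthesis of the sodium phenoxide with sodium bromoacetate, the standard route to aryloxyacetic acids.

Step 3
Reactants: 6 benzyl alcohol; 7 trichloroethylene
Product: 11 benzyl ethynyl ether, via dichlorovinyl ether 8 (not isolated), via chloroethynyl ether 9 (not isolated), via lithium acetylide 10 (not isolated)
Conditions: KH, THF, 0 °C; 7, –50 °C → rt; n-BuLi (2.3 equiv), –78 °C; H2O, –78 °C; cold pentane extraction, solution kept below 0 °C and used at once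
Reagents that add atoms: none
Why: Greene one-pot alkynyl ether synthesis (alkoxide substitution of trichloroethylene, then elimination and chlorine–lithium exchange with n-BuLi and cold protonation); the product is kept cold because benzyl alkynyl ethers rearrange sigmatropically on warming.

Step 4
Reactants: 5 [3,4,5-tris(benzyloxy)phenoxy]acetic acid; 11 benzyl ethynyl ether
Product: 14 racemic 3-(benzyloxy)-4-[3,4,5-tris(benzyloxy)phenoxy]cyclobut-2-en-1-one, via acid chloride 12 (not isolated), via aryloxyketene 13 (not isolated)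
Conditions: (COCl)2, DMF (cat.), CH2Cl2, 0 °C → rt, evaporate; then added slowly to 11 (3 equiv) and Et3N, Et2O–CH2Cl2, 0 → 20 °C
Reagents that add atoms: none
Why: ketene–alkynyl ether [2+2] cycloaddition, in which the aryloxyketene from dehydrochlorination is captured by the electron-rich alkyne, the unsubstituted alkyne carbon bonding to the ketene carbonyl carbon, so the 3-alkoxy-4-aryloxy isomer should form as a racemate.

**Ring A phenol (steps 5–6)**

Step 5
Reactants: 15 1,3,5-tris(benzyloxy)benzene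
Product: 16 2,4,6-tris(benzyloxy)benzaldehyde
Conditions: POCl3, DMF, 0 → 50 °C; then aq. NaOAc
Reagents that add atoms: N,N-dimethylformamide, CN(C)C=O; water, O
Why: Vilsmeier–Haack formylation of a phloroglucinol triether, whose three ring positions are equivalent and strongly activated.

Step 6
Reactants: 16 2,4,6-tris(benzyloxy)benzaldehyde
Product: 18 2,4,6-tris(benzyloxy)phenol, via aryl formate 17 (not isolated)
Conditions: mCPBA, CH2Cl2, 0 °C; then K2CO3 (cat.), MeOH, rt, under Ar
Reagents that add atoms: mCPBA (3-chloroperoxybenzoic acid), OOC(=O)c1cccc(Cl)c1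
Why: Baeyer–Villiger oxidation, favoured by two ortho and one para alkoxy groups on the migrating aryl; the electron-rich phenol is handled under argon.

**Ring B and the AB ynol ether (steps 7–15)**

Step 7
Reactants: 19 2,3,4-trihydroxybenzaldehyde
Product: 20 3,4-bis(benzyloxy)-2-hydroxybenzaldehyde
Conditions: BnBr (2.05 equiv), K2CO3 (2.1 equiv), DMF, 0 °C → rt
Reagents that add atoms: benzyl bromide, BrCc1ccccc1
Why: selective Williamson benzylation, the 2-hydroxyl being hydrogen-bonded to the formyl group and therefore the least nucleophilic of the three.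

Step 8
Reactants: 20 3,4-bis(benzyloxy)-2-hydroxybenzaldehyde
Product: 21 3,4-bis(benzyloxy)-5-bromo-2-hydroxybenzaldehyde
Conditions: NBS, MeCN, 0 °C → rt
Reagents that add atoms: N-bromosuccinimide, O=C1CCC(=O)N1Br
Why: electrophilic aromatic bromination at C5, the only position para to the free hydroxyl, ortho to an ether and meta to the formyl group.

Step 9
Reactants: 21 3,4-bis(benzyloxy)-5-bromo-2-hydroxybenzaldehyde
Product: 22 3,4-bis(benzyloxy)-5-bromo-2-(methoxymethoxy)benzaldehyde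
Conditions: MOMCl, iPr2NEt, CH2Cl2, 0 °C → rt
Reagents that add atoms: chloromethyl methyl ether, COCCl
Why: O-alkylation to the MOM acetal, which masks the future B4 oxygen and is orthogonal to benzyl ethers, peracid and basic copper coupling.

Step 10
Reactants: 22 3,4-bis(benzyloxy)-5-bromo-2-(methoxymethoxy)benzaldehyde
Product: 24 3,4-bis(benzyloxy)-5-bromo-2-(methoxymethoxy)phenol, via aryl formate 23 (not isolated)
Conditions: mCPBA, NaHCO3, CH2Cl2, 0 °C → rt; then K2CO3 (cat.), MeOH, rt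
Reagents that add atoms: mCPBA (3-chloroperoxybenzoic acid), OOC(=O)c1cccc(Cl)c1
Why: Baeyer–Villiger oxidation with ortho and para alkoxy groups on the migrating aryl turns the formyl carbon into the B3 oxygen; the buffer protects the MOM acetal and the aryl bromide is inert.

Step 11
Reactants: 24 3,4-bis(benzyloxy)-5-bromo-2-(methoxymethoxy)phenol
Product: 25 1,3,4-tris(benzyloxy)-5-bromo-2-(methoxymethoxy)benzene
Conditions: BnBr, K2CO3, DMF, rt
Reagents that add atoms: benzyl bromide, BrCc1ccccc1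
Why: Williamson benzylation of the only free phenol.

Step 12
Reactants: 25 1,3,4-tris(benzyloxy)-5-bromo-2-(methoxymethoxy)benzene; 18 2,4,6-tris(benzyloxy)phenol
Product: 26 1,3,4-tris(benzyloxy)-2-(methoxymethoxy)-5-[2,4,6-tris(benzyloxy)phenoxy]benzene
Conditions: CuI (10 mol %), picolinic acid (20 mol %), K3PO4, DMSO, 100 °C, degassed, Ar
Reagents that add atoms: none
Why: copper-catalysed Ullmann diaryl ether coupling with a picolinic acid ligand, a system developed for ortho-substituted phenols and aryl halides; ether and acetal groups are inert to phosphate base.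

Step 13
Reactants: 26 1,3,4-tris(benzyloxy)-2-(methoxymethoxy)-5-[2,4,6-tris(benzyloxy)phenoxy]benzene
Product: 27 2,3,6-tris(benzyloxy)-4-[2,4,6-tris(benzyloxy)phenoxy]phenol
Conditions: HCl (3 M), MeOH–THF, 45 °C
Reagents that add atoms: none
Why: acid-catalysed acetal exchange removes the MOM group while benzyl and diaryl ethers are untouched.

Step 14
Reactants: 27 2,3,6-tris(benzyloxy)-4-[2,4,6-tris(benzyloxy)phenoxy]phenol; 7 trichloroethylene
Product: 28 1,3,4-tris(benzyloxy)-2-[(E)-1,2-dichloroethenyloxy]-5-[2,4,6-tris(benzyloxy)phenoxy]benzene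
Conditions: K2CO3, DMF, 70 °C
Reagents that add atoms: none
Why: phenoxide substitution of trichloroethylene by elimination–addition, the known route to aryl (E)-1,2-dichlorovinyl ethers, which also works for ortho-substituted phenols because the transient dichloroalkyne is unhindered.

Step 15
Reactants: 28 1,3,4-tris(benzyloxy)-2-[(E)-1,2-dichloroethenyloxy]-5-[2,4,6-tris(benzyloxy)phenoxy]benzene
Product: 31 1,3,4-tris(benzyloxy)-2-(ethynyloxy)-5-[2,4,6-tris(benzyloxy)phenoxy]benzene, via chloroethynyl ether 29 (not isolated), via lithium acetylide 30 (not isolated)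
Conditions: n-BuLi (2.2 equiv), THF, –78 → –40 °C; then H2O, –78 °C; used without storage
Reagents that add atoms: none
Why: elimination of HCl followed by chlorine–lithium exchange and protonation (second stage of the Greene alkynyl ether synthesis), run cold so that benzyl ethers and the aryloxy leaving group are not attacked.

**Ring C and end game (steps 16–17)**

Step 16
Reactants: 14 racemic 3-(benzyloxy)-4-[3,4,5-tris(benzyloxy)phenoxy]cyclobut-2-en-1-one (1.5 equiv); 31 1,3,4-tris(benzyloxy)-2-(ethynyloxy)-5-[2,4,6-tris(benzyloxy)phenoxy]benzene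
Product: 36 3-(benzyloxy)-2-[3,4,5-tris(benzyloxy)phenoxy]-5-{2,3,6-tris(benzyloxy)-4-[2,4,6-tris(benzyloxy)phenoxy]phenoxy}phenol, via vinylketene 32 (not isolated), via vinylcyclobutenone 33 (not isolated), via dienylketene 34 (not isolated), via cyclohexadienone 35 (not isolated)
Conditions: toluene, 80 → 110 °C, sealed tube, Ar; then K2CO3, MeOH, rt
Reagents that add atoms: none
Why: Heat opens 14 by conrotatory four-electron ring opening, the donor aryloxy group on the sp3 carbon turning outward, to vinylketene 32, whose ketene C=C adds to the alkyne of 31 in a [2+2] cycloaddition (C2–C3 and C1–C6 formed) to give vinylcyclobutenone 33. A second four-electron opening gives dienylketene 34, and ring C closes by disrotatory six-electron electrocyclisation between the ketene carbon and the aryloxy-bearing terminus (C3–C4), dienone 35 then tautomerising to phenol 36. The closest known reaction is the Danheiser benzannulation of cyclobutenones with alkoxy- and siloxyalkynes to resorcinol monoethers. No stereocentre is formed, and the racemic centre of 14 becomes aromatic C4. The step needs one regiochemistry in the cycloaddition, and the polarity of the ynol ether secures it: the nucleophilic unsubstituted alkyne carbon bonds to the ketene carbonyl carbon, so the ring B oxygen ends meta to the new hydroxyl. The cyclobutenone is used in slight excess, and the carbonate–methanol treatment should return any product phenol that was acylated by vinylketene.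

Step 17
Reactants: 36 3-(benzyloxy)-2-[3,4,5-tris(benzyloxy)phenoxy]-5-{2,3,6-tris(benzyloxy)-4-[2,4,6-tris(benzyloxy)phenoxy]phenoxy}phenol
Product: 37 5-[2,3,6-trihydroxy-4-(2,4,6-trihydroxyphenoxy)phenoxy]-2-(3,4,5-trihydroxyphenoxy)benzene-1,3-diol (target)
Conditions: H2 (1 atm), 10% Pd/C, THF–MeOH, rt; filtration and concentration under Ar
Reagents that add atoms: none
Why: catalytic hydrogenolysis cleaves the ten benzyl ethers and leaves the diaryl ether bonds intact; no other reducible group is present.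

**Compound list**

1 | 3,4,5-tris(benzyloxy)benzaldehyde | O=Cc1cc(OCc2ccccc2)c(OCc2ccccc2)c(OCc2ccccc2)c1 | starting material
2 | 3,4,5-tris(benzyloxy)phenyl formate | O=COc1cc(OCc2ccccc2)c(OCc2ccccc2)c(OCc2ccccc2)c1 | intermediate
3 | 3,4,5-tris(benzyloxy)phenol | Oc1cc(OCc2ccccc2)c(OCc2ccccc2)c(OCc2ccccc2)c1 | intermediate
4 | bromoacetic acid | OC(=O)CBr | starting material
5 | [3,4,5-tris(benzyloxy)phenoxy]acetic acid | OC(=O)COc1cc(OCc2ccccc2)c(OCc2ccccc2)c(OCc2ccccc2)c1 | intermediate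
6 | benzyl alcohol | OCc1ccccc1 | starting material
7 | trichloroethylene | ClC=C(Cl)Cl | starting material
8 | benzyl (E)-1,2-dichlorovinyl ether | Cl/C=C(/Cl)OCc1ccccc1 | intermediate
9 | benzyl chloroethynyl ether | ClC#COCc1ccccc1 | intermediate
10 | lithium (benzyloxy)acetylide | [Li]C#COCc1ccccc1 | intermediate
11 | benzyl ethynyl ether | C#COCc1ccccc1 | intermediate
12 | [3,4,5-tris(benzyloxy)phenoxy]acetyl chloride | ClC(=O)COc1cc(OCc2ccccc2)c(OCc2ccccc2)c(OCc2ccccc2)c1 | intermediate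
13 | [3,4,5-tris(benzyloxy)phenoxy]ketene | O=C=COc1cc(OCc2ccccc2)c(OCc2ccccc2)c(OCc2ccccc2)c1 | intermediate
14 | racemic 3-(benzyloxy)-4-[3,4,5-tris(benzyloxy)phenoxy]cyclobut-2-en-1-one | O=C1C=C(OCc2ccccc2)C1Oc3cc(OCc4ccccc4)c(OCc4ccccc4)c(OCc4ccccc4)c3 | intermediate
15 | 1,3,5-tris(benzyloxy)benzene | c1c(OCc2ccccc2)cc(OCc2ccccc2)cc1OCc2ccccc2 | starting material
16 | 2,4,6-tris(benzyloxy)benzaldehyde | O=Cc1c(OCc2ccccc2)cc(OCc2ccccc2)cc1OCc2ccccc2 | intermediate
17 | 2,4,6-tris(benzyloxy)phenyl formate | O=COc1c(OCc2ccccc2)cc(OCc2ccccc2)cc1OCc2ccccc2 | intermediate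
18 | 2,4,6-tris(benzyloxy)phenol | Oc1c(OCc2ccccc2)cc(OCc2ccccc2)cc1OCc2ccccc2 | intermediate
19 | 2,3,4-trihydroxybenzaldehyde | O=Cc1ccc(O)c(O)c1O | starting material
20 | 3,4-bis(benzyloxy)-2-hydroxybenzaldehyde | O=Cc1ccc(OCc2ccccc2)c(OCc2ccccc2)c1O | intermediate
21 | 3,4-bis(benzyloxy)-5-bromo-2-hydroxybenzaldehyde | O=Cc1cc(Br)c(OCc2ccccc2)c(OCc2ccccc2)c1O | intermediate
22 | 3,4-bis(benzyloxy)-5-bromo-2-(methoxymethoxy)benzaldehyde | COCOc1c(C=O)cc(Br)c(OCc2ccccc2)c1OCc2ccccc2 | intermediate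
23 | 3,4-bis(benzyloxy)-5-bromo-2-(methoxymethoxy)phenyl formate | COCOc1c(OC=O)cc(Br)c(OCc2ccccc2)c1OCc2ccccc2 | intermediate
24 | 3,4-bis(benzyloxy)-5-bromo-2-(methoxymethoxy)phenol | COCOc1c(O)cc(Br)c(OCc2ccccc2)c1OCc2ccccc2 | intermediate
25 | 1,3,4-tris(benzyloxy)-5-bromo-2-(methoxymethoxy)benzene | COCOc1c(OCc2ccccc2)cc(Br)c(OCc2ccccc2)c1OCc2ccccc2 | intermediate
26 | 1,3,4-tris(benzyloxy)-2-(methoxymethoxy)-5-[2,4,6-tris(benzyloxy)phenoxy]benzene | COCOc1c(OCc2ccccc2)cc(Oc3c(OCc4ccccc4)cc(OCc4ccccc4)cc3OCc4ccccc4)c(OCc2ccccc2)c1OCc2ccccc2 | intermediate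
27 | 2,3,6-tris(benzyloxy)-4-[2,4,6-tris(benzyloxy)phenoxy]phenol | Oc1c(OCc2ccccc2)cc(Oc3c(OCc4ccccc4)cc(OCc4ccccc4)cc3OCc4ccccc4)c(OCc2ccccc2)c1OCc2ccccc2 | intermediate
28 | 1,3,4-tris(benzyloxy)-2-[(E)-1,2-dichloroethenyloxy]-5-[2,4,6-tris(benzyloxy)phenoxy]benzene | Cl/C=C(/Cl)Oc1c(OCc2ccccc2)cc(Oc3c(OCc4ccccc4)cc(OCc4ccccc4)cc3OCc4ccccc4)c(OCc2ccccc2)c1OCc2ccccc2 | intermediate
29 | 1,3,4-tris(benzyloxy)-2-(chloroethynyloxy)-5-[2,4,6-tris(benzyloxy)phenoxy]benzene | ClC#COc1c(OCc2ccccc2)cc(Oc3c(OCc4ccccc4)cc(OCc4ccccc4)cc3OCc4ccccc4)c(OCc2ccccc2)c1OCc2ccccc2 | intermediate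
30 | lithium acetylide of 31 | [Li]C#COc1c(OCc2ccccc2)cc(Oc3c(OCc4ccccc4)cc(OCc4ccccc4)cc3OCc4ccccc4)c(OCc2ccccc2)c1OCc2ccccc2 | intermediate
31 | 1,3,4-tris(benzyloxy)-2-(ethynyloxy)-5-[2,4,6-tris(benzyloxy)phenoxy]benzene | C#COc1c(OCc2ccccc2)cc(Oc3c(OCc4ccccc4)cc(OCc4ccccc4)cc3OCc4ccccc4)c(OCc2ccccc2)c1OCc2ccccc2 | intermediate
32 | 3-(benzyloxy)-4-[3,4,5-tris(benzyloxy)phenoxy]buta-1,3-dien-1-one (vinylketene, aryloxy trans to the ketene carbon chain) | O=C=C/C(OCc1ccccc1)=C/Oc2cc(OCc3ccccc3)c(OCc3ccccc3)c(OCc3ccccc3)c2 | intermediate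
33 | racemic 4-{1-(benzyloxy)-2-[3,4,5-tris(benzyloxy)phenoxy]ethenyl}-3-{2,3,6-tris(benzyloxy)-4-[2,4,6-tris(benzyloxy)phenoxy]phenoxy}cyclobut-2-en-1-one | O=C1C=C(Oc2c(OCc3ccccc3)cc(Oc4c(OCc5ccccc5)cc(OCc5ccccc5)cc4OCc5ccccc5)c(OCc3ccccc3)c2OCc3ccccc3)C1/C(OCc6ccccc6)=C/Oc7cc(OCc8ccccc8)c(OCc8ccccc8)c(OCc8ccccc8)c7 | intermediate
34 | 5-(benzyloxy)-6-[3,4,5-tris(benzyloxy)phenoxy]-3-{2,3,6-tris(benzyloxy)-4-[2,4,6-tris(benzyloxy)phenoxy]phenoxy}hexa-1,3,5-trien-1-one (dienylketene, central double bond cis) | O=C=C/C(Oc1c(OCc2ccccc2)cc(Oc3c(OCc4ccccc4)cc(OCc4ccccc4)cc3OCc4ccccc4)c(OCc2ccccc2)c1OCc2ccccc2)=C\C(OCc5ccccc5)=C\Oc6cc(OCc7ccccc7)c(OCc7ccccc7)c(OCc7ccccc7)c6 | intermediate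
35 | racemic 5-(benzyloxy)-6-[3,4,5-tris(benzyloxy)phenoxy]-3-{2,3,6-tris(benzyloxy)-4-[2,4,6-tris(benzyloxy)phenoxy]phenoxy}cyclohexa-2,4-dien-1-one | O=C1C=C(Oc2c(OCc3ccccc3)cc(Oc4c(OCc5ccccc5)cc(OCc5ccccc5)cc4OCc5ccccc5)c(OCc3ccccc3)c2OCc3ccccc3)C=C(OCc6ccccc6)C1Oc7cc(OCc8ccccc8)c(OCc8ccccc8)c(OCc8ccccc8)c7 | intermediate
36 | 3-(benzyloxy)-2-[3,4,5-tris(benzyloxy)phenoxy]-5-{2,3,6-tris(benzyloxy)-4-[2,4,6-tris(benzyloxy)phenoxy]phenoxy}phenol | Oc1cc(Oc2c(OCc3ccccc3)cc(Oc4c(OCc5ccccc5)cc(OCc5ccccc5)cc4OCc5ccccc5)c(OCc3ccccc3)c2OCc3ccccc3)cc(OCc6ccccc6)c1Oc7cc(OCc8ccccc8)c(OCc8ccccc8)c(OCc8ccccc8)c7 | intermediate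
37 | 5-[2,3,6-trihydroxy-4-(2,4,6-trihydroxyphenoxy)phenoxy]-2-(3,4,5-trihydroxyphenoxy)benzene-1,3-diol | Oc1cc(O)c(Oc2cc(O)c(Oc3cc(O)c(Oc4cc(O)c(O)c(O)c4)c(O)c3)c(O)c2O)c(O)c1 | target

**Step count**

Total: 17 steps. Longest linear sequence: 11 steps (19 to 37 through steps 7–17).

**Steps most likely to fail, with fallbacks**

Step 16. The terminal aryl ynol ether may polymerise or be hydrated on heating before the vinylketene is available, and the vinylogous-ester cyclobutenone may open slowly. The fallback sets out from 28. The acetylide 30 formed with n-BuLi is quenched with Me3SiCl instead of water, which should give 1,3,4-tris(benzyloxy)-2-[(trimethylsilyl)ethynyloxy]-5-[2,4,6-tris(benzyloxy)phenoxy]benzene F1, a carbon-capped ynol ether that can be purified, stored and heated. Benzannulation of F1 with 14 in toluene should give 3-(benzyloxy)-2-[3,4,5-tris(benzyloxy)phenoxy]-5-{2,3,6-tris(benzyloxy)-4-[2,4,6-tris(benzyloxy)phenoxy]phenoxy}-6-(trimethylsilyl)phenol F2, the silicon sitting on C2 of ring C. Ipso-protodesilylation of this electron-rich arylsilane with TFA in CH2Cl2 at 0 °C brings the route back at 36.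

Step 12. Both partners are electron-rich and ortho-substituted, so oxidative addition to the bromide may be slow and the phenoxide may be oxidised or the bromide reduced instead. The fallback sets out from 25 and reverses the polarity of ring B. Bromine–lithium exchange (n-BuLi, THF, –78 °C), B(OiPr)3 and mild aqueous hydrolysis should give [2,3,5-tris(benzyloxy)-4-(methoxymethoxy)phenyl]boronic acid F3. Chan–Lam coupling of F3 with 18 (Cu(OAc)2, pyridine, 4 Å molecular sieves, CH2Cl2, dry air, rt), a method that accepts 2,6-disubstituted phenols, returns to the route at 26.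

Step 4. Benzyl ethynyl ether may be lost by sigmatropic rearrangement and the aryloxyketene by dimerisation before they combine. The fallback sets out from 5 and uses commercial ethoxyacetylene, which cannot rearrange in this way, under the same acid chloride–Et3N conditions. This should give racemic 3-ethoxy-4-[3,4,5-tris(benzyloxy)phenoxy]cyclobut-2-en-1-one F4. Heating F4 with 31 as in step 16 should give 3-ethoxy-2-[3,4,5-tris(benzyloxy)phenoxy]-5-{2,3,6-tris(benzyloxy)-4-[2,4,6-tris(benzyloxy)phenoxy]phenoxy}phenol F5. Hydrogenolysis (H2, Pd/C) should then give 3-ethoxy-5-[2,3,6-trihydroxy-4-(2,4,6-trihydroxyphenoxy)phenoxy]-2-(3,4,5-trihydroxyphenoxy)phenol F6, and cleavage of the ethyl ether with BBr3 (CH2Cl2, –78 °C → rt) reaches the target 37.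

Further compounds
F1 | step 16 | 1,3,4-tris(benzyloxy)-2-[(trimethylsilyl)ethynyloxy]-5-[2,4,6-tris(benzyloxy)phenoxy]benzene | C[Si](C)(C)C#COc1c(OCc2ccccc2)cc(Oc3c(OCc4ccccc4)cc(OCc4ccccc4)cc3OCc4ccccc4)c(OCc2ccccc2)c1OCc2ccccc2
F2 | step 16 | 3-(benzyloxy)-2-[3,4,5-tris(benzyloxy)phenoxy]-5-{2,3,6-tris(benzyloxy)-4-[2,4,6-tris(benzyloxy)phenoxy]phenoxy}-6-(trimethylsilyl)phenol | Oc1c([Si](C)(C)C)c(Oc2c(OCc3ccccc3)cc(Oc4c(OCc5ccccc5)cc(OCc5ccccc5)cc4OCc5ccccc5)c(OCc3ccccc3)c2OCc3ccccc3)cc(OCc6ccccc6)c1Oc7cc(OCc8ccccc8)c(OCc8ccccc8)c(OCc8ccccc8)c7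
F3 | step 12 | [2,3,5-tris(benzyloxy)-4-(methoxymethoxy)phenyl]boronic acid | OB(O)c1cc(OCc2ccccc2)c(OCOC)c(OCc2ccccc2)c1OCc2ccccc2
F4 | step 4 | racemic 3-ethoxy-4-[3,4,5-tris(benzyloxy)phenoxy]cyclobut-2-en-1-one | CCOC1=CC(=O)C1Oc2cc(OCc3ccccc3)c(OCc3ccccc3)c(OCc3ccccc3)c2
F5 | step 4 | 3-ethoxy-2-[3,4,5-tris(benzyloxy)phenoxy]-5-{2,3,6-tris(benzyloxy)-4-[2,4,6-tris(benzyloxy)phenoxy]phenoxy}phenol | CCOc1cc(Oc2c(OCc3ccccc3)cc(Oc4c(OCc5ccccc5)cc(OCc5ccccc5)cc4OCc5ccccc5)c(OCc3ccccc3)c2OCc3ccccc3)cc(O)c1Oc6cc(OCc7ccccc7)c(OCc7ccccc7)c(OCc7ccccc7)c6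
F6 | step 4 | 3-ethoxy-5-[2,3,6-trihydroxy-4-(2,4,6-trihydroxyphenoxy)phenoxy]-2-(3,4,5-trihydroxyphenoxy)phenol | CCOc1cc(Oc2c(O)cc(Oc3c(O)cc(O)cc3O)c(O)c2O)cc(O)c1Oc4cc(O)c(O)c(O)c4
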